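**Plan**

1. Ring A is the central benzene: C1 carries the quinone-methide carbon, C2 a 4-hydroxyphenyl ring, C3 and C4 are CH, C5 carries CH2OH and C6 the arylethynyl group. The carbon substituents on C2, C1 and C6 sit on three adjacent ring atoms, the pattern left by a 2,6-dihaloaryl metal that reacts through two successive arynes (C1≡C6, then C1≡C2) and is finally trapped at C1.
2. Retrosynthesis: the quinone methide is opened to a triaryl carbinol (water and the MOM groups are put back). The two carbinol C–aryl bonds are cut back to a C1 methyl ester. Then C6–alkynyl, C2–aryl and C1–CO2H are cut in one operation to 2-bromo-4-chloro-3-iodo-1-[(methoxymethoxy)methyl]benzene, an alkynyl Grignard, an aryl Grignard and CO2.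
3. Forward: the trihalide comes in three steps from 2-bromo-4-chlorobenzoic acid and both Grignard reagents from 4-bromophenol. The one-pot alkynylation/arylation/carboxylation joins the pieces on ring A, esterification and double aryllithium addition add the last two rings, and acid removes five MOM groups and water.
4. Bromine is placed on C6 and chlorine on C2, so that the strongly directing chlorine controls the first addition (next to CH2OMOM) and the second aryne has one unsubstituted flank.
5. All four benzene rings are bought and no ring is formed. The target has neither a stereocentre nor a configurational double bond, so the only selectivity issue is regiochemistry.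

Key step: step 9

Remark: MOM = CH2OCH3. The Grignard solutions 8 and 11 are assumed to be titrated, and 11 to be free of unreacted alkyne, because a terminal alkyne would protonate the aryl Grignard intermediates of step 9.

**Route**

Step 1
Reactants: 1 2-bromo-4-chlorobenzoic acid
Product: 2 (2-bromo-4-chlorophenyl)methanol
Conditions: BH3·THF (2 equiv), THF, 0 → 23 °C; then H2O
Reagents that add atoms: none
Why: Borane reduction of a carboxylic acid proceeds through the acyloxyborane and should leave both aryl halides untouched.

Step 2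
Reactants: 2 (2-bromo-4-chlorophenyl)methanol
Product: 3 2-bromo-4-chloro-1-[(methoxymethoxy)methyl]benzene
Conditions: MOMCl (1.5 equiv), i-Pr2NEt (2 equiv), CH2Cl2, 0 → 23 °C
Reagents that add atoms: chloromethyl methyl ether, COCCl
Why: O-alkylation of the primary alcohol by the reactive α-chloro ether gives the MOM acetal, which is inert to amide bases and Grignard reagents.

Step 3
Reactants: 3 2-bromo-4-chloro-1-[(methoxymethoxy)methyl]benzene
Product: 5 2-bromo-4-chloro-3-iodo-1-[(methoxymethoxy)methyl]benzene, via aryllithium 4 (not isolated)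
Conditions: LiN(i-Pr)2 (1.1 equiv), THF, −78 °C, 1 h; then I2 (1.2 equiv) in THF, −78 °C
Reagents that add atoms: iodine, II
Why: Lithiation of a 1,3-dihaloarene should occur at the C–H flanked by bromine and chlorine, the most acidic ring position, and the aryllithium is stable at −78 °C long enough to be iodinated before it can lose LiBr.

Step 4
Reactants: 6 4-bromophenol
Product: 7 1-bromo-4-(methoxymethoxy)benzene
Conditions: MOMCl (1.3 equiv), i-Pr2NEt (1.6 equiv), CH2Cl2, 0 → 23 °C
Reagents that add atoms: chloromethyl methyl ether, COCCl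
Why: O-alkylation of the phenol gives an aryl MOM ether that tolerates magnesium and lithium reagents and is later removed by mild acid.

Step 5
Reactants: 7 1-bromo-4-(methoxymethoxy)benzene
Product: 8 [4-(methoxymethoxy)phenyl]magnesium bromide (THF solution)
Conditions: Mg turnings (1.2 equiv), I2 (crystal), THF, 45 °C; titration
Reagents that add atoms: magnesium, [Mg]
Why: Grignard formation by magnesium insertion into the aryl bromide; the acetal is inert to the organomagnesium.

Step 6
Reactants: 7 1-bromo-4-(methoxymethoxy)benzene
Product: 9 {[4-(methoxymethoxy)phenyl]ethynyl}trimethylsilane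
Conditions: Me3SiC≡CH (1.3 equiv), PdCl2(PhCN)2 (3 mol %), P(t-Bu)3 (6 mol %), CuI (2 mol %), i-Pr2NH, dioxane, 23 °C
Reagents that add atoms: ethynyltrimethylsilane, C#C[Si](C)(C)C
Why: Sonogashira coupling, in which the bulky electron-rich phosphine allows oxidative addition of the electron-rich aryl bromide at room temperature and the silyl cap prevents double coupling.

Step 7
Reactants: 9 {[4-(methoxymethoxy)phenyl]ethynyl}trimethylsilane
Product: 10 1-ethynyl-4-(methoxymethoxy)benzene
Conditions: K2CO3 (0.2 equiv), MeOH, 23 °C
Reagents that add atoms: none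
Why: Methoxide-mediated protodesilylation of the alkynylsilane; the acetal is stable to base.

Step 8
Reactants: 10 1-ethynyl-4-(methoxymethoxy)benzene
Product: 11 {[4-(methoxymethoxy)phenyl]ethynyl}magnesium bromide (THF solution)
Conditions: EtMgBr (1.0 equiv), THF, 0 → 45 °C, 1 h
Reagents that add atoms: ethylmagnesium bromide, CC[Mg]Br
Why: Acid–base metalation of the sp C–H by the alkyl Grignard is irreversible through loss of ethane.

Step 9
Reactants: 5 2-bromo-4-chloro-3-iodo-1-[(methoxymethoxy)methyl]benzene; 11 {[4-(methoxymethoxy)phenyl]ethynyl}magnesium bromide; 8 [4-(methoxymethoxy)phenyl]magnesium bromide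
Product: 17 3-[(methoxymethoxy)methyl]-6-[4-(methoxymethoxy)phenyl]-2-{[4-(methoxymethoxy)phenyl]ethynyl}benzoic acid, via bromochloroaryl Grignard 12 (not isolated), via chloroaryne 13 (not isolated), via alkynylchloroaryl Grignard 14 (not isolated), via alkynylaryne 15 (not isolated), via arylalkynylaryl Grignard 16 (not isolated)
Conditions: i-PrMgCl·LiCl (1.05 equiv), THF, −40 °C, 30 min; 11 (2 equiv), −40 → 23 °C, 12 h; 8 (5 equiv), 65 °C, 8 h; CO2 (gas), −20 → 23 °C; 1 M HCl, 0 °C, to pH 3
Reagents that add atoms: carbon dioxide, O=C=O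
Why: Proposed new method: iodine–magnesium exchange, faster than exchange at bromine or chlorine, gives Grignard 12, which on warming to room temperature loses MgBrCl (bromide being the better leaving group) to form aryne 13; chlorine on C2 polarises the strained bond so that the rod-shaped acetylide 11 adds at the remote carbon C6, next to the CH2OMOM group whose oxygens can pre-coordinate magnesium, and the metal returns to C1 in 14. Only at reflux should 14 lose MgBrCl to give aryne 15, which the more nucleophilic aryl Grignard 8, added in excess at this point, attacks at the unsubstituted flank C2, remote from the inductively withdrawing alkynyl group, and the C1 Grignard 16, flanked by an aryl ring and a slim alkyne, is then carboxylated by CO2. The closest known reaction type is the one-pot two-aryne synthesis of 2,6-diarylphenylmagnesium halides from 2,6-dihaloiodobenzenes with electrophilic trapping, together with the addition of metal acetylides to arynes; new is the ordered use of two different carbon nucleophiles gated by the bromide/chloride difference in leaving-group ability. No ring closes and no stereocentre is formed. The step needs one nucleophile per aryne and the right regiochemistry at each: the first is secured by the temperature gap between bromide and chloride loss and by the higher aryne affinity of the sp2 Grignard over leftover 11, the second by the inductive directing effect of chlorine in 13 and by the substituted versus unsubstituted flanks of 15.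

Step 10
Reactants: 17 3-[(methoxymethoxy)methyl]-6-[4-(methoxymethoxy)phenyl]-2-{[4-(methoxymethoxy)phenyl]ethynyl}benzoic acid (crude, after acid–base extraction)
Product: 18 methyl 3-[(methoxymethoxy)methyl]-6-[4-(methoxymethoxy)phenyl]-2-{[4-(methoxymethoxy)phenyl]ethynyl}benzoate
Conditions: MeI (3 equiv), K2CO3 (2 equiv), DMF, 23 °C
Reagents that add atoms: iodomethane, CI
Why: O-methylation of the carboxylate by nucleophilic substitution takes place at the unhindered oxygen, so the two ortho substituents do not interfere, and room temperature should keep the carboxylate from adding to the neighbouring alkyne.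

Step 11
Reactants: 18 methyl 3-[(methoxymethoxy)methyl]-6-[4-(methoxymethoxy)phenyl]-2-{[4-(methoxymethoxy)phenyl]ethynyl}benzoate; 7 1-bromo-4-(methoxymethoxy)benzene
Product: 21 {3-[(methoxymethoxy)methyl]-6-[4-(methoxymethoxy)phenyl]-2-{[4-(methoxymethoxy)phenyl]ethynyl}phenyl}bis[4-(methoxymethoxy)phenyl]methanol, via aryllithium 19 (not isolated), via diaryl ketone 20 (not isolated)
Conditions: 7 (4 equiv), n-BuLi (3.9 equiv), THF, −78 °C, 30 min; then 18, −78 → 0 °C; aq. NH4Cl, −20 °C
Reagents that add atoms: none
Why: Bromine–lithium exchange gives aryllithium 19, which adds twice to the ester (double organolithium addition) because ketone 20 is more electrophilic than 18 and the linear alkyne leaves the carbonyl accessible; the cold quench should keep the lithium alkoxide from closing onto the alkyne.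

Step 12
Reactants: 21 {3-[(methoxymethoxy)methyl]-6-[4-(methoxymethoxy)phenyl]-2-{[4-(methoxymethoxy)phenyl]ethynyl}phenyl}bis[4-(methoxymethoxy)phenyl]methanol
Product: 23 selaginellin, via triarylmethylium chloride 22 (not isolated)
Conditions: 3 M aq. HCl, MeOH/THF (1:1), 45 °C; then aq. NaHCO3 to pH 7
Reagents that add atoms: none
Why: Acid ionises the triaryl carbinol to the triarylmethyl cation and cleaves the five MOM acetals by methanolysis, the positive charge meanwhile deactivating the ortho alkyne toward protonation; on neutralisation cation 22 loses a phenolic proton to give the quinone methide (fuchsone formation from a 4-hydroxytriarylmethanol).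

**Compound list**

1 | 2-bromo-4-chlorobenzoic acid | OC(=O)c1ccc(Cl)cc1Br | starting material
2 | (2-bromo-4-chlorophenyl)methanol | OCc1ccc(Cl)cc1Br | intermediate
3 | 2-bromo-4-chloro-1-[(methoxymethoxy)methyl]benzene | COCOCc1ccc(Cl)cc1Br | intermediate
4 | {2-bromo-6-chloro-3-[(methoxymethoxy)methyl]phenyl}lithium | COCOCc1ccc(Cl)c([Li])c1Br | intermediate
5 | 2-bromo-4-chloro-3-iodo-1-[(methoxymethoxy)methyl]benzene | COCOCc1ccc(Cl)c(I)c1Br | intermediate
6 | 4-bromophenol | Oc1ccc(Br)cc1 | starting material
7 | 1-bromo-4-(methoxymethoxy)benzene | COCOc1ccc(Br)cc1 | intermediate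
8 | [4-(methoxymethoxy)phenyl]magnesium bromide | COCOc1ccc([Mg]Br)cc1 | intermediate
9 | {[4-(methoxymethoxy)phenyl]ethynyl}trimethylsilane | COCOc1ccc(C#C[Si](C)(C)C)cc1 | intermediate
10 | 1-ethynyl-4-(methoxymethoxy)benzene | COCOc1ccc(C#C)cc1 | intermediate
11 | {[4-(methoxymethoxy)phenyl]ethynyl}magnesium bromide | COCOc1ccc(C#C[Mg]Br)cc1 | intermediate
12 | {2-bromo-6-chloro-3-[(methoxymethoxy)methyl]phenyl}magnesium chloride | COCOCc1ccc(Cl)c([Mg]Cl)c1Br | intermediate
13 | 3-chloro-6-[(methoxymethoxy)methyl]benzyne | COCOCC1=CC=C(Cl)C#C1 | intermediate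
14 | (6-chloro-3-[(methoxymethoxy)methyl]-2-{[4-(methoxymethoxy)phenyl]ethynyl}phenyl)magnesium bromide | COCOCc1ccc(Cl)c([Mg]Br)c1C#Cc1ccc(OCOC)cc1 | intermediate
15 | 4-[(methoxymethoxy)methyl]-3-{[4-(methoxymethoxy)phenyl]ethynyl}benzyne | COCOCC1=C(C#Cc2ccc(OCOC)cc2)C#CC=C1 | intermediate
16 | (3-[(methoxymethoxy)methyl]-6-[4-(methoxymethoxy)phenyl]-2-{[4-(methoxymethoxy)phenyl]ethynyl}phenyl)magnesium bromide | COCOCc1ccc(-c2ccc(OCOC)cc2)c([Mg]Br)c1C#Cc1ccc(OCOC)cc1 | intermediate
17 | 3-[(methoxymethoxy)methyl]-6-[4-(methoxymethoxy)phenyl]-2-{[4-(methoxymethoxy)phenyl]ethynyl}benzoic acid | COCOCc1ccc(-c2ccc(OCOC)cc2)c(C(=O)O)c1C#Cc1ccc(OCOC)cc1 | intermediate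
18 | methyl 3-[(methoxymethoxy)methyl]-6-[4-(methoxymethoxy)phenyl]-2-{[4-(methoxymethoxy)phenyl]ethynyl}benzoate | COCOCc1ccc(-c2ccc(OCOC)cc2)c(C(=O)OC)c1C#Cc1ccc(OCOC)cc1 | intermediate
19 | [4-(methoxymethoxy)phenyl]lithium | COCOc1ccc([Li])cc1 | intermediate
20 | {3-[(methoxymethoxy)methyl]-6-[4-(methoxymethoxy)phenyl]-2-{[4-(methoxymethoxy)phenyl]ethynyl}phenyl}[4-(methoxymethoxy)phenyl]methanone | COCOCc1ccc(-c2ccc(OCOC)cc2)c(C(=O)c2ccc(OCOC)cc2)c1C#Cc1ccc(OCOC)cc1 | intermediate
21 | {3-[(methoxymethoxy)methyl]-6-[4-(methoxymethoxy)phenyl]-2-{[4-(methoxymethoxy)phenyl]ethynyl}phenyl}bis[4-(methoxymethoxy)phenyl]methanol | COCOCc1ccc(-c2ccc(OCOC)cc2)c(C(O)(c2ccc(OCOC)cc2)c2ccc(OCOC)cc2)c1C#Cc1ccc(OCOC)cc1 | intermediate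
22 | bis(4-hydroxyphenyl){3-(hydroxymethyl)-6-(4-hydroxyphenyl)-2-[(4-hydroxyphenyl)ethynyl]phenyl}methylium chloride (O-protonated selaginellin) | OCc1ccc(-c2ccc(O)cc2)c([C+](c2ccc(O)cc2)c2ccc(O)cc2)c1C#Cc1ccc(O)cc1.[Cl-] | intermediate
23 | selaginellin | O=C1C=CC(=C(c2ccc(O)cc2)c2c(-c3ccc(O)cc3)ccc(CO)c2C#Cc2ccc(O)cc2)C=C1 | target

**Step count**

Total: 12 steps. Longest linear sequence: 8 steps (4, 6, 7, 8, 9, 10, 11, 12, from 4-bromophenol); the ring A branch (1, 2, 3, 9, 10, 11, 12) has 7.

**Steps most likely to fail**

Step 9 (Proposed new method). Capture of the first aryne by the weakly nucleophilic magnesium acetylide may be slower than its reaction with Grignard 12 itself, which would give oligomers. Chloride loss may begin before bromide loss is complete, which would give double alkynylation. Leftover 11 may compete with 8 for the second aryne. Addition to aryne 13 may also occur in part at the carbon next to chlorine.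

The fallback uses only known cross-coupling chemistry; it sets out from 3 and comes back at 18. Aryllithium 4, generated as in step 3, is quenched at −78 °C with methyl chloroformate instead of iodine to give methyl 2-bromo-6-chloro-3-[(methoxymethoxy)methyl]benzoate F1. Sonogashira coupling of the C–Br bond of F1 with alkyne 10 (PdCl2(PPh3)2, CuI, Et3N, 70 °C), which leaves the chloride alone, should give methyl 6-chloro-3-[(methoxymethoxy)methyl]-2-{[4-(methoxymethoxy)phenyl]ethynyl}benzoate F2. Suzuki–Miyaura coupling of the aryl chloride with [4-(methoxymethoxy)phenyl]boronic acid F3 (from Grignard 8 and B(OMe)3, then aqueous acid), under Pd(OAc)2/SPhos, K3PO4, toluene/H2O, 90 °C, should then give ester 18.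

Step 12. The stabilised triarylmethyl cation forms as soon as acid is added. It may be captured by methanol, chloride or the C2 aryl ring, and it may slow cleavage of the remaining acetals, above all the benzylic alkyl MOM ether. Harsher acid would then start to hydrate the electron-rich alkyne or close it onto a neighbouring hydroxyl group.

The fallback moves the acid step to a stage where no such cation can form and ends with a fluoride deprotection; it sets out from 18 and comes back at 23. Ester 18 is treated with HCl in MeOH at 40 °C to give methyl 3-(hydroxymethyl)-6-(4-hydroxyphenyl)-2-[(4-hydroxyphenyl)ethynyl]benzoate F5. Silylation (TBSCl, imidazole, DMF) gives methyl 3-{[(tert-butyldimethylsilyl)oxy]methyl}-6-{4-[(tert-butyldimethylsilyl)oxy]phenyl}-2-({4-[(tert-butyldimethylsilyl)oxy]phenyl}ethynyl)benzoate F6. 4-Bromophenol 6 is silylated to (4-bromophenoxy)(tert-butyl)dimethylsilane F7, which with n-BuLi at −78 °C gives {4-[(tert-butyldimethylsilyl)oxy]phenyl}lithium F8. Double addition of F8 to F6 should give {3-{[(tert-butyldimethylsilyl)oxy]methyl}-6-{4-[(tert-butyldimethylsilyl)oxy]phenyl}-2-({4-[(tert-butyldimethylsilyl)oxy]phenyl}ethynyl)phenyl}bis{4-[(tert-butyldimethylsilyl)oxy]phenyl}methanol F9. Bu4NF buffered with AcOH in THF removes the five silyl groups, and the 4-hydroxyphenyl carbinol should lose water on work-up with dilute acetic acid to give 23.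

Step 11. The ester carbonyl sits between an aryl ring and an alkyne, so the sequence may stall at the ketone stage, or the tertiary lithium alkoxide may add to the neighbouring alkyne on warming.

The fallback separates the two additions and uses a less basic, more carbonyl-selective organometallic for the second; it sets out from 17 and comes back at 21. Acid 17 is converted into its lithium salt (LiOH, then drying) and treated with aryllithium 19 (2 equiv, THF, 0 °C). Aqueous work-up of the gem-diolate releases ketone 20, which is isolated. Aryllithium 19 is transmetalated with anhydrous CeCl3 at −78 °C to [4-(methoxymethoxy)phenyl]cerium dichloride F4, which should add to the hindered ketone 20 at −78 °C and give carbinol 21 after a cold NH4Cl quench.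

**Further compounds**

F1 | step 9 | methyl 2-bromo-6-chloro-3-[(methoxymethoxy)methyl]benzoate | COCOCc1ccc(Cl)c(C(=O)OC)c1Br
F2 | step 9 | methyl 6-chloro-3-[(methoxymethoxy)methyl]-2-{[4-(methoxymethoxy)phenyl]ethynyl}benzoate | COCOCc1ccc(Cl)c(C(=O)OC)c1C#Cc1ccc(OCOC)cc1
F3 | step 9 | [4-(methoxymethoxy)phenyl]boronic acid | COCOc1ccc(B(O)O)cc1
F4 | step 11 | [4-(methoxymethoxy)phenyl]cerium dichloride | COCOc1ccc([Ce](Cl)Cl)cc1
F5 | step 12 | methyl 3-(hydroxymethyl)-6-(4-hydroxyphenyl)-2-[(4-hydroxyphenyl)ethynyl]benzoate | OCc1ccc(-c2ccc(O)cc2)c(C(=O)OC)c1C#Cc1ccc(O)cc1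
F6 | step 12 | methyl 3-{[(tert-butyldimethylsilyl)oxy]methyl}-6-{4-[(tert-butyldimethylsilyl)oxy]phenyl}-2-({4-[(tert-butyldimethylsilyl)oxy]phenyl}ethynyl)benzoate | CC(C)(C)[Si](C)(C)OCc1ccc(-c2ccc(O[Si](C)(C)C(C)(C)C)cc2)c(C(=O)OC)c1C#Cc1ccc(O[Si](C)(C)C(C)(C)C)cc1
F7 | step 12 | (4-bromophenoxy)(tert-butyl)dimethylsilane | CC(C)(C)[Si](C)(C)Oc1ccc(Br)cc1
F8 | step 12 | {4-[(tert-butyldimethylsilyl)oxy]phenyl}lithium | CC(C)(C)[Si](C)(C)Oc1ccc([Li])cc1
F9 | step 12 | {3-{[(tert-butyldimethylsilyl)oxy]methyl}-6-{4-[(tert-butyldimethylsilyl)oxy]phenyl}-2-({4-[(tert-butyldimethylsilyl)oxy]phenyl}ethynyl)phenyl}bis{4-[(tert-butyldimethylsilyl)oxy]phenyl}methanol | CC(C)(C)[Si](C)(C)OCc1ccc(-c2ccc(O[Si](C)(C)C(C)(C)C)cc2)c(C(O)(c2ccc(O[Si](C)(C)C(C)(C)C)cc2)c2ccc(O[Si](C)(C)C(C)(C)C)cc2)c1C#Cc1ccc(O[Si](C)(C)C(C)(C)C)cc1
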